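## Retrosynthetic overview

1. The oxepane ring and C18 come last, from a 7-endo anti-Markovnikov photoredox hydroalkoxylation of the tertiary C3–OH onto the C14 isopropenyl group.
2. The 10-membered carbocycle (nine-membered oxonane) is closed by RCM of a cis-2,5-disubstituted tetrahydrofuran. The THF, C9 and C8 come from oxocarbenium allylation of a dioxolane, with C2–OH (set by CBS reduction) as the internal nucleophile.
3. C3/C4 come from a Z-olefin epoxidation followed by anti-opening. C11/C12 come from iodolactonization and deiodination of the Diels–Alder cyclohexene.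
4. The cyclohexene core (C1, C10, C14) comes from an organocatalytic iminium Diels–Alder between a dienal and a dienyl dioxolane.
5. Ring order: cyclohexene → bridged lactone (temporary) → THF → 10-membered carbocycle/oxonane (RCM) → oxepane.

Assumptions (one line each):
- The (2R,5R)-imidazolidinone is the catalyst enantiomer that gives the natural absolute configuration (if the opposite series results, use the (2S,5S) catalyst).
- C6 of 22–28 is racemic and irrelevant, since it is destroyed in Step 20.
- RCM gives the ring-Z C3=C4 olefin.
- Epoxidation occurs from the peripheral face.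

## Route

**Step 1**
Reactants: 1 methacrolein; 2 (formylmethylene)triphenylphosphorane
Product: 3 (2E)-4-methylpenta-2,4-dienal
Conditions: toluene, 80 °C
Reagents that add atoms: none (2 is the reactant)
Why: Wittig olefination with a stabilized ylide gives the E-enal.

**Step 2**
Reactants: 3; 4 1,2-bis(trimethylsilyloxy)ethane
Product: 5 2-[(1E)-3-methylbuta-1,3-dienyl]-1,3-dioxolane
Conditions: TMSOTf (cat.), CH2Cl2, −78 → 0 °C
Reagents that add atoms: 4, C[Si](C)(C)OCCO[Si](C)(C)C (gives the OCH2CH2O unit)
Why: Noyori acetalization masks C9 as a dioxolane, a latent oxocarbenium.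

**Step 3**
Reactants: 3 (dienophile, 1 equiv); 5 (diene, 3 equiv); 6 (2R,5R)-imidazolidinone·TfOH (20 mol%)
Product: 7 2-(1,3-dioxolan-2-yl)-4-methyl-6-(prop-1-en-2-yl)cyclohex-3-ene-1-carbaldehyde (CHO cis to dioxolanyl, trans to isopropenyl)
Conditions: CH2Cl2, H2O (2 equiv), −40 °C, 48 h
Reagents that add atoms: none
Why: This is an iminium-catalysed Diels–Alder (MacMillan type), and catalyst 6 shields one face of the (E)-iminium, which sets C1 and C14. Endo addition of the (E)-diene makes C10 cis to the CHO. The 2-methyl and 1-alkyl groups on the diene direct the "para/ortho" regiochemistry (C13–C14 and C10–C1 bonds). The trans C1/C14 relationship comes from the E-dienophile.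

**Step 4**
Reactants: 7
Product: 8 the corresponding carboxylic acid
Conditions: NaClO2, NaH2PO4, 2-methylbut-2-ene, t-BuOH/H2O, rt
Reagents that add atoms: NaClO2, O=Cl[O-].[Na+] (adds O)
Why: Pinnick oxidation is chemoselective for the aldehyde over the alkenes and acetal; no stereocentre is touched.

**Step 5**
Reactants: 8
Product: 9 bridged iodolactone (C2 carbonyl bonded through O to C11; C12 bears Me and I, with I anti to the lactone oxygen)
Conditions: I2, NaHCO3, MeCN, 0 °C
Reagents that add atoms: iodine, II
Why: Iodolactonization. The axial carboxylate (cis to the dioxolanyl, trans to the isopropenyl) closes onto C11 of the more nucleophilic trisubstituted ring olefin in the 1,3-diaxial sense to give the bridged γ-lactone. The iodonium forms on the opposite face and opens trans-diaxially, so C11–O is cis to C2 and C9 and I sits on C12. The 1,1-disubstituted isopropenyl group reacts with I+ much more slowly under these kinetic, buffered conditions.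

**Step 6**
Reactants: 9
Product: 10 bridged lactone (C12–H anti to the lactone oxygen, Me cis to it)
Conditions: Bu3SnH, AIBN, benzene, 80 °C
Reagents that add atoms: none (hydride only)
Why: Radical deiodination. H is delivered to the tertiary C12 radical from the face away from the lactone bridge (axial H), leaving Me equatorial and cis to C11–O, as in the target.

**Step 7**
Reactants: 10
Product: 11 hydroxy Weinreb amide (C11–OH; C2 is the amide carbonyl)
Conditions: MeNH(OMe)·HCl, i-PrMgCl, THF, −20 °C
Reagents that add atoms: N,O-dimethylhydroxylamine, CNOC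
Why: Grignard-mediated aminolysis opens the strained bridged lactone and frees C11–OH with no stereochemical change.

**Step 8**
Reactants: 11
Product: 12 C11 acetate
Conditions: Ac2O, DMAP, Et3N, CH2Cl2, rt
Reagents that add atoms: acetic anhydride, CC(=O)OC(C)=O
Why: Acylation installs the C11 acetate of the target and prevents re-lactonization.

**Step 9**
Reactants: 12; 13 isopropenylmagnesium bromide
Product: 14 isopropenyl ketone (C2=O, with C3=CH2 and a C3 methyl)
Conditions: THF, −20 °C, 1.3 equiv 13, quench cold
Reagents that add atoms: 13, C=C(C)[Mg]Br (gives the C3/Me/C4-terminus fragment)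
Why: Weinreb ketone synthesis. The chelated tetrahedral intermediate prevents over-addition, and at −20 °C with a slight excess of Grignard reagent, amide addition is much faster than attack on the hindered secondary acetate.

**Step 10**
Reactants: 14; 15 Me-CBS oxazaborolidine (10 mol%, one enantiomer)
Product: 16 allylic alcohol (C2-(S)-OH)
Conditions: BH3·SMe2, THF, −20 °C
Reagents that add atoms: none (hydride only)
Why: Corey–Bakshi–Shibata reduction sets the C2 carbinol by catalyst control. The branched ring carbon C1 is treated as the large ketone substituent and the isopropenyl as the small one, the enantiomer of 15 being chosen to give the (S) alcohol matching the target C2.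

**Step 11**
Reactants: 17 2-bromoallyltrimethylsilane; 18 DMF
Product: 19 2-[(trimethylsilyl)methyl]acrolein
Conditions: t-BuLi (2 equiv), Et2O, −78 °C; then 18
Reagents that add atoms: 18, CN(C)C=O (gives the CHO)
Why: Li–Br exchange then Bouveault formylation; the allylsilane is untouched.

**Step 12**
Reactants: 19; 20 allylmagnesium bromide
Product: 21 2-[(trimethylsilyl)methyl]hexa-1,5-dien-3-ol
Conditions: THF, −78 °C
Reagents that add atoms: 20, C=CC[Mg]Br (gives C4–C5)
Why: 1,2-addition of the Grignard reagent to the enal.

**Step 13**
Reactants: 21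
Product: 22 allylsilane TBS ether (racemic at C6)
Conditions: TBSCl, imidazole, DMF, rt
Reagents that add atoms: TBSCl, CC(C)(C)[Si](C)(C)Cl
Why: Silylation protects C6–O (the stereocentre is later oxidized).

**Step 14**
Reactants: 16; 22
Product: 23 cis-fused tetrahydrofuran with C9 bearing the C8–C7(=CH2)–C6(OTBS)–C5–C4H=CH2 chain
Conditions: TMSOTf (1.2 equiv), CH2Cl2, −78 → −40 °C
Reagents that add atoms: 22 (contributes C8–C4 and the C7 methylene); TMSOTf adds nothing
Why: Hosomi–Sakurai allylation of an acetal. TMSOTf opens the dioxolane and the C2–OH traps the oxocarbenium intramolecularly to form the cis-fused THF. The re-ionized cyclic oxocarbenium is then attacked at C9 by the 2-substituted allylsilane from the convex face. This sets C9 with the C8 chain cis to the C3 chain (2,5-cis).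

**Step 15**
Reactants: 23
Product: 24 macrocycle (10-membered carbocycle/oxonane) with ring-Z trisubstituted C3=C4
Conditions: Hoveyda–Grubbs II (10 mol%), toluene, 1 mM, 60 °C
Reagents that add atoms: none (ethylene lost)
Why: Ring-closing metathesis of the C3 isopropenyl with the C4 vinyl group across the cis-2,5 chains. The 1,1-disubstituted C7 and C14 olefins are unreactive.

**Step 16**
Reactants: 24
Product: 25 C3–C4 cis-epoxide
Conditions: DMDO, acetone/CH2Cl2, 0 °C
Reagents that add atoms: DMDO, CC1(C)OO1 (adds O)
Why: Electrophilic epoxidation is chemoselective for the trisubstituted Z-olefin over the 1,1-disubstituted olefins, as in limonene. Peripheral-face attack fixes the C4 configuration and the face of the epoxide oxygen at C3.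

**Step 17**
Reactants: 25
Product: 26 C3 tertiary alcohol / C4 secondary alcohol (anti-diol)
Conditions: HClO4 (aq, 0.05 M), THF/H2O, 0 °C
Reagents that add atoms: water, O
Why: Acid-catalysed epoxide hydrolysis goes by SN2-like attack at the tertiary C3 with inversion. The β-ether oxygen at C2 disfavours a free cation. This gives the C3/C4 configuration of the target (anti-addition to a Z-olefin).

**Step 18**
Reactants: 26
Product: 27 C4 octanoate
Conditions: octanoyl chloride, pyridine, DMAP, CH2Cl2, 0 °C
Reagents that add atoms: octanoyl chloride, CCCCCCCC(=O)Cl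
Why: Acylation selectively esterifies the secondary C4–OH; the tertiary C3–OH is unreactive.

**Step 19**
Reactants: 27
Product: 28 C6 allylic alcohol
Conditions: HF·pyridine, pyridine, THF, 0 °C
Reagents that add atoms: none (hydrogen only)
Why: Buffered, mildly acidic desilylation avoids base-promoted 1,3-acyl migration from C4 to C6.

**Step 20**
Reactants: 28
Product: 29 α-methylene ketone (C6=O, C7=CH2)
Conditions: Dess–Martin periodinane, NaHCO3, CH2Cl2, 0 °C
Reagents that add atoms: none
Why: Oxidation of the secondary allylic alcohol destroys the C6 stereocentre; the tertiary alcohol is inert.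

**Step 21**
Reactants: 29
Product: 30 Asbestinin 16
Conditions: 9-mesityl-10-methylacridinium BF4 (5 mol%), 2-phenylmalononitrile (20 mol%), DCE (0.02 M), blue LEDs (450 nm), rt, 24 h
Reagents that add atoms: none (isomerization)
Why: Proposed new method: the excited acridinium oxidizes the isopropenyl group (the electron-poor α-methylene ketone is not oxidized) to its radical cation. The tertiary C3–OH adds to the unsubstituted terminus C19 (7-endo, anti-Markovnikov) because that gives the tertiary C18 radical. This radical takes H from the malononitrile HAT donor on the less hindered convex face, which sets C18. The competing 6-exo Markovnikov closure at C18 (a gem-dimethyl tetrahydropyran) is disfavoured by the radical-cation charge distribution. The closest known reaction is Nicewicz-type anti-Markovnikov photoredox hydroetherification, here extended to a tertiary-alcohol nucleophile, seven-membered ring closure and a caged polyfunctional substrate. A C–H acid replaces the usual thiol HAT donor to avoid thia-Michael addition to the enone.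

## Compound list
1 | methacrolein | C=C(C)C=O | starting material
2 | (formylmethylene)triphenylphosphorane | O=CC=P(c1ccccc1)(c1ccccc1)c1ccccc1 | starting material
3 | (2E)-4-methylpenta-2,4-dienal | C=C(C)/C=C/C=O | intermediate
4 | 1,2-bis(trimethylsilyloxy)ethane | C[Si](C)(C)OCCO[Si](C)(C)C | starting material
5 | 2-[(1E)-3-methylbuta-1,3-dienyl]-1,3-dioxolane | C=C(C)/C=C/C1OCCO1 | intermediate
6 | (2R,5R)-5-benzyl-2-tert-butyl-3-methylimidazolidin-4-one, TfOH salt (organocatalyst) | CN1[C@H](C(C)(C)C)N[C@H](Cc2ccccc2)C1=O | starting material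
7 | cyclohexene aldehyde (Diels–Alder adduct) | O=C[C@H]1[C@H](C(C)=C)CC(C)=C[C@H]1C2OCCO2 | intermediate
8 | cyclohexene carboxylic acid | OC(=O)[C@H]1[C@H](C(C)=C)CC(C)=C[C@H]1C2OCCO2 | intermediate
9 | bridged iodolactone | O=C1O[C@H]2[C@@H](C3OCCO3)[C@@H]1[C@H](C(C)=C)C[C@]2(C)I | intermediate
10 | bridged lactone (deiodinated) | O=C1O[C@H]2[C@@H](C3OCCO3)[C@@H]1[C@H](C(C)=C)C[C@H]2C | intermediate
11 | hydroxy Weinreb amide | CON(C)C(=O)[C@H]1[C@H](C(C)=C)C[C@@H](C)[C@@H](O)[C@H]1C2OCCO2 | intermediate
12 | acetoxy Weinreb amide | CON(C)C(=O)[C@H]1[C@H](C(C)=C)C[C@@H](C)[C@@H](OC(C)=O)[C@H]1C2OCCO2 | intermediate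
13 | isopropenylmagnesium bromide | C=C(C)[Mg]Br | starting material
14 | isopropenyl ketone | C=C(C)C(=O)[C@H]1[C@H](C(C)=C)C[C@@H](C)[C@@H](OC(C)=O)[C@H]1C2OCCO2 | intermediate
15 | 2-methyl-CBS-oxazaborolidine (catalyst; one enantiomer, drawn without its configuration) | CB1OC(c2ccccc2)(c2ccccc2)C2CCCN12 | starting material
16 | allylic alcohol (C2-S) | C=C(C)[C@@H](O)[C@H]1[C@H](C(C)=C)C[C@@H](C)[C@@H](OC(C)=O)[C@H]1C2OCCO2 | intermediate
17 | 2-bromoallyltrimethylsilane | C=C(Br)C[Si](C)(C)C | starting material
18 | N,N-dimethylformamide | CN(C)C=O | starting material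
19 | 2-[(trimethylsilyl)methyl]acrolein | C=C(C[Si](C)(C)C)C=O | intermediate
20 | allylmagnesium bromide | C=CC[Mg]Br | starting material
21 | 2-[(trimethylsilyl)methyl]hexa-1,5-dien-3-ol | C=CCC(O)C(=C)C[Si](C)(C)C | intermediate
22 | allylsilane TBS ether (racemic at C6) | C=CCC(O[Si](C)(C)C(C)(C)C)C(=C)C[Si](C)(C)C | intermediate
23 | THF with C9 side chain (C6 epimeric mixture) | C=CCC(O[Si](C)(C)C(C)(C)C)C(=C)C[C@@H]1O[C@H](C(C)=C)[C@H]2[C@H](C(C)=C)C[C@@H](C)[C@@H](OC(C)=O)[C@H]21 | intermediate
24 | Z-macrocyclic olefin | C=C1C[C@@H]2O[C@H](/C(C)=C\CC1O[Si](C)(C)C(C)(C)C)[C@H]3[C@H](C(C)=C)C[C@@H](C)[C@@H](OC(C)=O)[C@H]32 | intermediate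
25 | C3–C4 epoxide | C=C1C[C@@H]2O[C@H]([C@]3(C)O[C@@H]3CC1O[Si](C)(C)C(C)(C)C)[C@H]4[C@H](C(C)=C)C[C@@H](C)[C@@H](OC(C)=O)[C@H]42 | intermediate
26 | C3/C4 diol | C=C1C[C@@H]2O[C@H]([C@@](C)(O)[C@H](O)CC1O[Si](C)(C)C(C)(C)C)[C@H]3[C@H](C(C)=C)C[C@@H](C)[C@@H](OC(C)=O)[C@H]32 | intermediate
27 | C4 octanoate | C=C1C[C@@H]2O[C@H]([C@@](C)(O)[C@H](OC(=O)CCCCCCC)CC1O[Si](C)(C)C(C)(C)C)[C@H]3[C@H](C(C)=C)C[C@@H](C)[C@@H](OC(C)=O)[C@H]32 | intermediate
28 | C6 allylic alcohol | C=C1C[C@@H]2O[C@H]([C@@](C)(O)[C@H](OC(=O)CCCCCCC)CC1O)[C@H]3[C@H](C(C)=C)C[C@@H](C)[C@@H](OC(C)=O)[C@H]32 | intermediate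
29 | enone precursor | C=C1C[C@@H]2O[C@H]([C@@](C)(O)[C@H](OC(=O)CCCCCCC)CC1=O)[C@H]3[C@H](C(C)=C)C[C@@H](C)[C@@H](OC(C)=O)[C@H]32 | intermediate
30 | Asbestinin 16 | C=C1C[C@@H]2O[C@H]3[C@H]4[C@@H](C[C@@H](C)[C@@H](OC(C)=O)[C@H]42)[C@@H](C)CO[C@@]3(C)[C@H](OC(=O)CCCCCCC)CC1=O | target

## Totals
- Total steps: 21.
- Longest linear sequence: 18 (Steps 1–10, 14–21).

## Three steps most likely to fail
1. **Step 21 (proposed new method).** The 7-endo closure with a tertiary alcohol may lose to 6-exo Markovnikov closure or to side reactions of the enone, and C18 selectivity is uncertain.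
   - Fallback (known chemistry): hydroborate the C14 isopropenyl group at the stage of 12 (where it is the only alkene) with 9-BBN, then NaBO3 oxidation, and protect the C19 alcohol as its PMB ether. Carry this material through Steps 9–16. Then remove PMB with DDQ and close the oxepane by CSA-promoted 7-exo opening of the C3–C4 epoxide at tertiary C3 (inversion), which gives the C3–O–C19 ether and the C4–OH directly and replaces Steps 17 and 21. Then run Steps 18–20 and separate the C18 epimers.
2. **Step 15 (RCM).** Forming a trisubstituted Z-olefin in a nine-membered oxonane bridged to the cyclohexane may fail or give the wrong geometry.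
   - Fallback: use 17 in place of 22 in Step 14 to put a vinyl bromide at C7. Do E-selective cross-metathesis of the C3 isopropenyl with 4-(TBSO)but-1-ene, then syn-dihydroxylation of the acyclic E-olefin (OsO4, NMO), which gives the same C3/C4 relative configuration as Z-epoxide/anti-opening. Protect the diol as an acetonide, unmask the C6 aldehyde, and close the C6–C7 bond by intramolecular Nozaki–Hiyama–Kishi coupling (CrCl2/NiCl2). Then carry on with C4 octanoylation and oxidation of the C6 allylic alcohol to the enone.
3. **Step 14 (oxocarbenium allylation).** The 2,5-cis selectivity may be poor, or the isopropenyl groups and TBS ether may not survive TMSOTf.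
   - Fallback: hydrolyse the dioxolane to the C9 aldehyde and set C9 by reagent-controlled addition of the corresponding 2-substituted allylboronate. Then form the THF by Pd-catalysed intramolecular allylic etherification (Tsuji–Trost) of the C2 allylic carbonate with the C9 alkoxide.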